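**Retrosynthetic overview**

1. The target is reached from the doubly protected tetralone 22 by removing the pyranone methoxymethyl ether and then the C3 silyl ether.
2. The strategy rests on ring B (C1 to C4, C4a, C8a; C1 ketone, C3 carbinol): it is a 5-oxygenated cyclohex-2-enone whose C2=C3 bond becomes the ring fusion C8a=C4a. Ring A (C4a, C5, C6, C7, C8, C8a) is therefore disconnected at C8–C8a and C4a–C5 into bromoenone 7 and a vinylketene acetal 19 that carries C5 to C8 with the pyranone (C5), the isopentyl group (C6) and the phenol oxygen (C8).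
3. Diene 19 comes from ester 17 by silylation of its dienolate. Ester 17 comes from a Negishi coupling of the lateral zinc reagent of MOM-protected triacetic acid lactone with the enol triflate of methyl 6-methyl-3-oxoheptanoate.
4. Bromoenone 7 comes from cis,cis-cyclohexane-1,3,5-triol by monosilylation, lipase desymmetrization, oxidation with loss of acetic acid, and α-bromination.
5. Ring order: the pyranone ring and ring B are bought as rings; ring A is the only ring formed, last, in step 10.

Key step: step 10

Assumption: the lipase in step 2 is taken to acylate the R-configured carbinol of meso diol 2 (the usual preference of lipases for secondary alcohols, the silyloxy-bearing ring arm being the larger group). The carbonyl then ends up on the S carbinol carbon and C3 of the target is R.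
Remark: the aryl–pyranone bond is taken to rotate freely, since the target has no axial descriptor.

**Route**

Step 1
Reactants: 1 cis,cis-cyclohexane-1,3,5-triol
Product: 2 all-cis-5-[(tert-butyldimethylsilyl)oxy]cyclohexane-1,3-diol (meso)
Conditions: TBSCl (1 equiv), imidazole, DMF, 0 °C → rt; 1 in threefold excess, recovered
Reagents that add atoms: tert-butyldimethylsilyl chloride, CC(C)(C)[Si](C)(C)Cl
Why: Statistical monosilylation of a triol with three equivalent hydroxyls can give only one mono-ether, and the excess of triol should hold back double silylation; the product is meso, so no stereochemistry is set here.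

Step 2
Reactants: 2 all-cis-5-[(tert-butyldimethylsilyl)oxy]cyclohexane-1,3-diol
Product: 3 (1R,3S,5S)-3-[(tert-butyldimethylsilyl)oxy]-5-hydroxycyclohexyl acetate
Conditions: Candida antarctica lipase B (immobilised), vinyl acetate, MTBE, 30 °C
Reagents that add atoms: vinyl acetate, C=COC(C)=O
Why: Lipase-catalysed irreversible transesterification desymmetrizes the meso diol by acylating one enantiotopic hydroxyl (the R carbinol, see assumption); this fixes the absolute configuration of the silyloxy-bearing carbon, the future C3.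

Step 3
Reactants: 3 (1R,3S,5S)-3-[(tert-butyldimethylsilyl)oxy]-5-hydroxycyclohexyl acetate
Product: 5 (R)-5-[(tert-butyldimethylsilyl)oxy]cyclohex-2-en-1-one, via acetoxy ketone 4 (not isolated)
Conditions: n-Pr4N[RuO4] (5 mol %), NMO, 4 Å MS, CH2Cl2, rt; then Et3N, 0 °C → rt
Reagents that add atoms: none
Why: Ley–Griffith oxidation gives the β-acetoxy ketone, which should lose acetic acid by E1cB elimination far faster than silanol because acetate is the much better leaving group; the silyloxy stereocentre is not touched.

Step 4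
Reactants: 5 (R)-5-[(tert-butyldimethylsilyl)oxy]cyclohex-2-en-1-one
Product: 7 (R)-2-bromo-5-[(tert-butyldimethylsilyl)oxy]cyclohex-2-en-1-one, via dibromo ketone 6 (not isolated)
Conditions: Br2, CH2Cl2, 0 °C; then Et3N, 0 °C
Reagents that add atoms: bromine, BrBr
Why: Bromine addition to the enone followed by E1cB dehydrobromination (removal of the acidic C2 hydrogen, loss of the C3 bromide) is the standard α-bromination of cyclohexenones; the short exposure to Et3N at 0 °C should not eliminate the silyloxy group.

Step 5
Reactants: 8 4-methylpentanoyl chloride, 9 Meldrum's acid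
Product: 11 methyl 6-methyl-3-oxoheptanoate, via acyl Meldrum's acid 10 (not isolated)
Conditions: pyridine, CH2Cl2, 0 °C → rt; then MeOH, reflux
Reagents that add atoms: methanol, CO
Why: C-acylation of Meldrum's acid followed by methanolysis with loss of acetone and CO2 is a dependable β-keto ester synthesis and places the isopentyl chain on the ketone carbon (the future C6).

Step 6
Reactants: 11 methyl 6-methyl-3-oxoheptanoate
Product: 12 methyl (Z)-6-methyl-3-{[(trifluoromethyl)sulfonyl]oxy}hept-2-enoate
Conditions: Tf2O, sat. aq. LiOH, toluene, 5–10 °C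
Reagents that add atoms: trifluoromethanesulfonic anhydride, O=S(=O)(OS(=O)(=O)C(F)(F)F)C(F)(F)F
Why: O-triflation of the chelated lithium enolate of a β-keto ester should give the Z enol triflate; the geometry is of no consequence later, because all isomers of 17 give the same dienolate in step 9.

Step 7
Reactants: 13 4-hydroxy-6-methyl-2H-pyran-2-one (triacetic acid lactone)
Product: 14 4-(methoxymethoxy)-6-methyl-2H-pyran-2-one
Conditions: MOMCl, i-Pr2NEt, CH2Cl2, 0 °C → rt
Reagents that add atoms: chloromethyl methyl ether, COCCl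
Why: O-alkylation of the vinylogous acid at the 4-oxygen with a hard alkoxymethyl chloride masks the acidic hydroxyl for the organometallic steps.

Step 8
Reactants: 14 4-(methoxymethoxy)-6-methyl-2H-pyran-2-one, 12 methyl (Z)-6-methyl-3-{[(trifluoromethyl)sulfonyl]oxy}hept-2-enoate
Product: 17 methyl (Z)-3-{[4-(methoxymethoxy)-2-oxo-2H-pyran-6-yl]methyl}-6-methylhept-2-enoate, via lateral lithium species 15 (not isolated), via organozinc chloride 16 (not isolated)
Conditions: 14 (2.2 equiv), LiN(i-Pr)2, THF, −78 °C; ZnCl2, −78 → 0 °C; then 12, Pd(PPh3)4 (5 mol %), THF, 0 °C → rt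
Reagents that add atoms: none
Why: Lateral deprotonation of the 6-methyl group, transmetalation to zinc and Negishi coupling with the electron-poor alkenyl triflate should join the pyranone CH2 to the triflate carbon with retention; the zinc reagent is used in excess because the product is the stronger carbon acid.

Step 9
Reactants: 17 methyl (Z)-3-{[4-(methoxymethoxy)-2-oxo-2H-pyran-6-yl]methyl}-6-methylhept-2-enoate
Product: 19 6-[(1E,3Z)-4-methoxy-2-(3-methylbutyl)-4-[(trimethylsilyl)oxy]buta-1,3-dien-1-yl]-4-(methoxymethoxy)-2H-pyran-2-one, via lithium dienolate 18 (not isolated)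
Conditions: LiN(SiMe3)2, THF, −78 °C; TMSCl, −78 → 0 °C; pentane, filtration under Ar; used crude at once
Reagents that add atoms: chlorotrimethylsilane, C[Si](C)(C)Cl
Why: Deprotonation of the doubly activated CH2 (γ to the ester, lateral to the pyranone) and O-silylation of the ester dienolate is the usual vinylketene acetal synthesis; silylation is expected on the ester oxygen (the nearer acceptor, with the lactone kept intact), and the delocalized anion should settle into the extended geometry with the pyranone trans to C7, which the s-cis diene needs.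

Step 10
Reactants: 19 6-[(1E,3Z)-4-methoxy-2-(3-methylbutyl)-4-[(trimethylsilyl)oxy]buta-1,3-dien-1-yl]-4-(methoxymethoxy)-2H-pyran-2-one, 7 (R)-2-bromo-5-[(tert-butyldimethylsilyl)oxy]cyclohex-2-en-1-one
Product: 22 (R)-3-[(tert-butyldimethylsilyl)oxy]-8-hydroxy-5-[4-(methoxymethoxy)-2-oxo-2H-pyran-6-yl]-6-(3-methylbutyl)-3,4-dihydronaphthalen-1(2H)-one, via bromo ketal cycloadduct 20 (not isolated), via aryl trimethylsilyl ether 21 (not isolated)
Conditions: 19 (1.5 equiv), 2,6-lutidine (3 equiv), PhMe, 80 °C; then 2,6-lutidinium tosylate (10 mol %), 40 °C; aq. NH4Cl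
Reagents that add atoms: none
Why: The electron-rich 1,1-dioxygenated diene 19 and the α-bromoenone 7 should combine in a normal-demand, asynchronous [4+2] cycloaddition in which the diene terminus C5 bonds first to the enone β-carbon C4a and the acetal carbon C8 then closes onto the brominated α-carbon C8a; this is the known benzannulation of vinylketene acetals with α-halo enones and haloquinones (Diels–Alder reaction followed by elimination). Ring A is closed as a six-membered carbocycle by suprafacial addition across C8a=C4a to give the cis-fused adduct 20, whose four new sp3 centres (C4a, C5, C8, C8a) are all erased on aromatization, so no new stereocentre has to be controlled and C3 is carried in unchanged from 7. Because Br on C8a and H on C4a are cis in 20, aromatization is not expected to begin with an anti E2 loss of HBr: the allylic mixed ketal at C8 should ionize under the buffered acid and lose the C5 hydrogen (allylic and activated by the pyranone), a 1,4-loss of methanol that gives a 1-silyloxycyclohexa-1,3-diene, and loss of HBr from this diene to lutidine is then driven by aromatization to 21. Aqueous work-up should cleave the labile peri aryl trimethylsilyl ether to the hydrogen-bonded phenol 22. The step needs the regiochemistry C5 to C4a and C8 to C8a, which the matched polarization of the ketene acetal (nucleophilic at C5) and of the enone (electrophilic at C4a) secures, and it needs aromatization to outpace β-elimination of the C3 silyloxy group, which the weak, hindered base (too weak to enolize the C1 ketone) and the poor leaving-group ability of silanolate secure.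

Step 11
Reactants: 22 (R)-3-[(tert-butyldimethylsilyl)oxy]-8-hydroxy-5-[4-(methoxymethoxy)-2-oxo-2H-pyran-6-yl]-6-(3-methylbutyl)-3,4-dihydronaphthalen-1(2H)-one
Product: 23 (R)-3-[(tert-butyldimethylsilyl)oxy]-8-hydroxy-5-(4-hydroxy-2-oxo-2H-pyran-6-yl)-6-(3-methylbutyl)-3,4-dihydronaphthalen-1(2H)-one
Conditions: TFA, n-PrSH, CH2Cl2, 0 °C
Reagents that add atoms: none
Why: The methoxymethyl ether of a vinylogous acid is as labile as a MOM ester and should be cleaved by brief acid treatment (acetal cleavage), the thiol trapping the methoxymethyl cation before it can alkylate C3 of the freed pyranone or the phenol ring; any partial loss of the silyl ether is harmless because step 12 removes it.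

Step 12
Reactants: 23 (R)-3-[(tert-butyldimethylsilyl)oxy]-8-hydroxy-5-(4-hydroxy-2-oxo-2H-pyran-6-yl)-6-(3-methylbutyl)-3,4-dihydronaphthalen-1(2H)-one
Product: 24 (R)-3,8-dihydroxy-5-(4-hydroxy-2-oxo-2H-pyran-6-yl)-6-(3-methylbutyl)-3,4-dihydronaphthalen-1(2H)-one (target)
Conditions: HF·pyridine, pyridine, THF, 0 °C → rt; work-up at pH 5–6
Reagents that add atoms: none
Why: Fluoride-mediated Si–O cleavage under buffered, weakly acidic conditions should free the C3 hydroxyl without a base that could dehydrate the β-hydroxy ketone to the naphthol; the C–O bond at C3 is not broken, so the R configuration is kept.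

**Compound list**

1 | cis,cis-cyclohexane-1,3,5-triol | O[C@@H]1C[C@H](O)C[C@H](O)C1 | starting material
2 | all-cis-5-[(tert-butyldimethylsilyl)oxy]cyclohexane-1,3-diol (meso) | O[C@@H]1C[C@H](O[Si](C)(C)C(C)(C)C)C[C@H](O)C1 | intermediate
3 | (1R,3S,5S)-3-[(tert-butyldimethylsilyl)oxy]-5-hydroxycyclohexyl acetate | O[C@@H]1C[C@H](O[Si](C)(C)C(C)(C)C)C[C@H](OC(C)=O)C1 | intermediate
4 | (1S,3R)-3-[(tert-butyldimethylsilyl)oxy]-5-oxocyclohexyl acetate | O=C1C[C@H](O[Si](C)(C)C(C)(C)C)C[C@H](OC(C)=O)C1 | intermediate
5 | (R)-5-[(tert-butyldimethylsilyl)oxy]cyclohex-2-en-1-one | O=C1C[C@H](O[Si](C)(C)C(C)(C)C)CC=C1 | intermediate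
6 | (5S)-2,3-dibromo-5-[(tert-butyldimethylsilyl)oxy]cyclohexan-1-one (C2 and C3 not defined) | O=C1C[C@H](O[Si](C)(C)C(C)(C)C)CC(Br)C1Br | intermediate
7 | (R)-2-bromo-5-[(tert-butyldimethylsilyl)oxy]cyclohex-2-en-1-one | O=C1C[C@H](O[Si](C)(C)C(C)(C)C)CC=C1Br | intermediate
8 | 4-methylpentanoyl chloride | CC(C)CCC(=O)Cl | starting material
9 | Meldrum's acid (2,2-dimethyl-1,3-dioxane-4,6-dione) | CC1(C)OC(=O)CC(=O)O1 | starting material
10 | 5-(1-hydroxy-4-methylpentylidene)-2,2-dimethyl-1,3-dioxane-4,6-dione | CC(C)CCC(O)=C1C(=O)OC(C)(C)OC1=O | intermediate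
11 | methyl 6-methyl-3-oxoheptanoate | COC(=O)CC(=O)CCC(C)C | intermediate
12 | methyl (Z)-6-methyl-3-{[(trifluoromethyl)sulfonyl]oxy}hept-2-enoate | COC(=O)/C=C(\OS(=O)(=O)C(F)(F)F)CCC(C)C | intermediate
13 | 4-hydroxy-6-methyl-2H-pyran-2-one | Cc1cc(O)cc(=O)o1 | starting material
14 | 4-(methoxymethoxy)-6-methyl-2H-pyran-2-one | Cc1cc(OCOC)cc(=O)o1 | intermediate
15 | {[4-(methoxymethoxy)-2-oxo-2H-pyran-6-yl]methyl}lithium | [Li]Cc1cc(OCOC)cc(=O)o1 | intermediate
16 | {[4-(methoxymethoxy)-2-oxo-2H-pyran-6-yl]methyl}zinc chloride | Cl[Zn]Cc1cc(OCOC)cc(=O)o1 | intermediate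
17 | methyl (Z)-3-{[4-(methoxymethoxy)-2-oxo-2H-pyran-6-yl]methyl}-6-methylhept-2-enoate | COC(=O)/C=C(\Cc1cc(OCOC)cc(=O)o1)CCC(C)C | intermediate
18 | lithium dienolate of 17 | CO/C(O[Li])=C/C(CCC(C)C)=C/c1cc(OCOC)cc(=O)o1 | intermediate
19 | 6-[(1E,3Z)-4-methoxy-2-(3-methylbutyl)-4-[(trimethylsilyl)oxy]buta-1,3-dien-1-yl]-4-(methoxymethoxy)-2H-pyran-2-one | CO/C(O[Si](C)(C)C)=C/C(CCC(C)C)=C/c1cc(OCOC)cc(=O)o1 | intermediate
20 | (3R)-8a-bromo-3-[(tert-butyldimethylsilyl)oxy]-8-methoxy-5-[4-(methoxymethoxy)-2-oxo-2H-pyran-6-yl]-6-(3-methylbutyl)-8-[(trimethylsilyl)oxy]-3,4,4a,5,8,8a-hexahydronaphthalen-1(2H)-one (cis-fused; C4a, C5, C8, C8a not defined) | COC1(O[Si](C)(C)C)C=C(CCC(C)C)C(c2cc(OCOC)cc(=O)o2)C2C[C@@H](O[Si](C)(C)C(C)(C)C)CC(=O)C12Br | intermediate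
21 | (R)-3-[(tert-butyldimethylsilyl)oxy]-5-[4-(methoxymethoxy)-2-oxo-2H-pyran-6-yl]-6-(3-methylbutyl)-8-[(trimethylsilyl)oxy]-3,4-dihydronaphthalen-1(2H)-one | CC(C)CCc1cc(O[Si](C)(C)C)c2c(c1-c1cc(OCOC)cc(=O)o1)C[C@@H](O[Si](C)(C)C(C)(C)C)CC2=O | intermediate
22 | (R)-3-[(tert-butyldimethylsilyl)oxy]-8-hydroxy-5-[4-(methoxymethoxy)-2-oxo-2H-pyran-6-yl]-6-(3-methylbutyl)-3,4-dihydronaphthalen-1(2H)-one | CC(C)CCc1cc(O)c2c(c1-c1cc(OCOC)cc(=O)o1)C[C@@H](O[Si](C)(C)C(C)(C)C)CC2=O | intermediate
23 | (R)-3-[(tert-butyldimethylsilyl)oxy]-8-hydroxy-5-(4-hydroxy-2-oxo-2H-pyran-6-yl)-6-(3-methylbutyl)-3,4-dihydronaphthalen-1(2H)-one | CC(C)CCc1cc(O)c2c(c1-c1cc(O)cc(=O)o1)C[C@@H](O[Si](C)(C)C(C)(C)C)CC2=O | intermediate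
24 | (R)-3,8-dihydroxy-5-(4-hydroxy-2-oxo-2H-pyran-6-yl)-6-(3-methylbutyl)-3,4-dihydronaphthalen-1(2H)-one | CC(C)CCc1cc(O)c2c(c1-c1cc(O)cc(=O)o1)C[C@@H](O)CC2=O | target

**Step count and risks**

Total step count: 12. Longest linear sequence: 7 steps (steps 1, 2, 3, 4, 10, 11, 12; the diene branch through steps 5, 6, 8, 9, 10, 11, 12 is equally long).

Steps most likely to fail:

1. Step 10. The diene is in conjugation with the electron-poor pyranone and may add too slowly to the moderately reactive bromoenone or react stepwise through C7. The cis-disposed HBr may also not be lost without forcing, and forcing would invite β-elimination of the silyloxy group with aromatization of ring B. The fallback sets out from 5 and replaces bromine by a sulfinyl group, which activates the dienophile more strongly and leaves by a thermal syn-elimination that the cis geometry favours. PhSCl in CH2Cl2 at −78 °C should add across the enone to give (5S)-5-[(tert-butyldimethylsilyl)oxy]-3-chloro-2-(phenylsulfanyl)cyclohexan-1-one F1, which with Et3N should lose HCl to give (R)-5-[(tert-butyldimethylsilyl)oxy]-2-(phenylsulfanyl)cyclohex-2-en-1-one F2. Oxidation with mCPBA (1 equiv, −78 °C) should give (5R)-5-[(tert-butyldimethylsilyl)oxy]-2-(phenylsulfinyl)cyclohex-2-en-1-one F3 as a mixture at sulfur, which does not matter. Cycloaddition of F3 with 19 in toluene at 80–110 °C should give the sulfinyl ketal cycloadduct F4; syn-elimination of benzenesulfenic acid across C8a–C4a and 1,4-loss of methanol lead to 21, and aqueous work-up comes back to the route at 22.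

2. Step 8. The product is a stronger carbon acid than 14, so proton transfer to the zinc reagent may stall the coupling. A second vinylation, or coupling through a ring carbon of the ambident zinc species, is also possible. The fallback sets out from 12 and 14 and reverses the polarity of the partners. Miyaura borylation of 12 (B2pin2, PdCl2(dppf), K2CO3, dioxane, 80 °C) should give methyl (E)-6-methyl-3-(4,4,5,5-tetramethyl-1,3,2-dioxaborolan-2-yl)hept-2-enoate F5. Radical bromination of 14 (NBS, AIBN, PhCF3, 80 °C) should give 6-(bromomethyl)-4-(methoxymethoxy)-2H-pyran-2-one F6. Suzuki–Miyaura coupling of F5 with F6 (Pd(PPh3)4, K2CO3, THF/H2O, 50 °C) comes back to the route at 17; no strongly basic organometallic is present.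

3. Step 2. The lipase may show the opposite enantiotopic preference or an insufficient one, which would give the wrong or an impure enantiomer of the enone. The fallback sets out from 2 and runs the desymmetrization in the hydrolytic direction. Acetylation (Ac2O, pyridine, DMAP) should give all-cis-5-[(tert-butyldimethylsilyl)oxy]cyclohexane-1,3-diyl diacetate F7. A lipase or esterase, chosen by screening to cleave the acetate on the S-configured carbon (pH 7 phosphate buffer, rt), leaves the R acetate and comes back to the route at 3. An enzyme that acylates the wrong hydroxyl in step 2 should cleave exactly that acetate here.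

**Further compounds**

F1 | step 10 | (5S)-5-[(tert-butyldimethylsilyl)oxy]-3-chloro-2-(phenylsulfanyl)cyclohexan-1-one | O=C1C[C@H](O[Si](C)(C)C(C)(C)C)CC(Cl)C1Sc1ccccc1
F2 | step 10 | (R)-5-[(tert-butyldimethylsilyl)oxy]-2-(phenylsulfanyl)cyclohex-2-en-1-one | O=C1C[C@H](O[Si](C)(C)C(C)(C)C)CC=C1Sc1ccccc1
F3 | step 10 | (5R)-5-[(tert-butyldimethylsilyl)oxy]-2-(phenylsulfinyl)cyclohex-2-en-1-one | O=C1C[C@H](O[Si](C)(C)C(C)(C)C)CC=C1S(=O)c1ccccc1
F4 | step 10 | (3R)-3-[(tert-butyldimethylsilyl)oxy]-8-methoxy-5-[4-(methoxymethoxy)-2-oxo-2H-pyran-6-yl]-6-(3-methylbutyl)-8a-(phenylsulfinyl)-8-[(trimethylsilyl)oxy]-3,4,4a,5,8,8a-hexahydronaphthalen-1(2H)-one | COC1(O[Si](C)(C)C)C=C(CCC(C)C)C(c2cc(OCOC)cc(=O)o2)C2C[C@@H](O[Si](C)(C)C(C)(C)C)CC(=O)C12S(=O)c1ccccc1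
F5 | step 8 | methyl (E)-6-methyl-3-(4,4,5,5-tetramethyl-1,3,2-dioxaborolan-2-yl)hept-2-enoate | COC(=O)/C=C(\B1OC(C)(C)C(C)(C)O1)CCC(C)C
F6 | step 8 | 6-(bromomethyl)-4-(methoxymethoxy)-2H-pyran-2-one | BrCc1cc(OCOC)cc(=O)o1
F7 | step 2 | all-cis-5-[(tert-butyldimethylsilyl)oxy]cyclohexane-1,3-diyl diacetate | CC(=O)O[C@@H]1C[C@H](O[Si](C)(C)C(C)(C)C)C[C@H](OC(C)=O)C1
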